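**Plan** (atom labels are those of the labdane skeleton of the target: ring B = C5–C10, C2 = lactone carbonyl, C3 = free carboxyl)

1. Retrosynthesis cuts C14–C15 and C13–C14 (two methylene transfers onto a C13 methyl ketone), C11–C12 (Wittig), the lactone C8–O bond (iodolactonisation), C1–C2 (Arndt–Eistert insertion of C1), then C5–C6 and C9–C10 together (intramolecular Diels–Alder) and the ester tether.
2. Enabling feature: ring B carries the contiguous stereocentres C5, C10 and C9, and the carbon on C10 (future C2) and C11 on C9 are trans-1,2 neighbours that can be tied as a γ-lactone, so a dienyl ester of an (E)-2-methylalkenoic acid maps onto ring B.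
3. Forward: an acid (C3–C5, C10, C20, future C2) and a dienol (C6–C9, C11, C17) are joined as an ester; heating closes ring B and the trans-fused γ-lactone at once; the lactone is opened, C1 inserted, the auxiliary carbon cut off to leave C11 as aldehyde, the chain grown to C13, the bridged δ-lactone closed onto C8, and C14 and C15 added last.
4. Stereochemistry: a temporary stereocentre on the tether carbon C11 (from (R)-solketal) steers the diene face through allylic 1,3-strain with the C8 methyl and so fixes C9, C10 and C5 in the absolute sense; the (E)-dienophile gives C5/C10 and the exo tether the trans fusion; C8 follows from anti iodolactonisation by the C10 acetate arm; C13 from a catalyst-controlled Corey–Chaykovsky epoxidation; the C11 stereocentre is then erased by glycol cleavage.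

Key step: step 10

Assumption: the (R)-binaphthoxide complex in step 20 is taken to deliver methylene to the ketone face that gives the (13R)-epoxide; if a model methyl ketone shows the opposite sense, the (S)-binaphthoxide complex is used instead.

**Step 1**
Reactants: 1 3-hydroxy-2,2-dimethylpropanoic acid
Product: 2 prop-2-en-1-yl 3-hydroxy-2,2-dimethylpropanoate
Conditions: allyl bromide, K2CO3, DMF, 20 °C
Reagents that add atoms: allyl bromide, C=CCBr
Why: The potassium carboxylate is alkylated by SN2 at allyl bromide (carboxylate O-alkylation), while the neopentyl hydroxyl is not ionised by carbonate and stays free.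

**Step 2**
Reactants: 2 prop-2-en-1-yl 3-hydroxy-2,2-dimethylpropanoate
Product: 3 prop-2-en-1-yl 2,2-dimethyl-3-oxopropanoate
Conditions: TEMPO (10 mol %), PhI(OAc)2, CH2Cl2, 20 °C
Reagents that add atoms: none
Why: Oxoammonium (TEMPO) oxidation should stop at the aldehyde, which cannot enolise because its α-carbon is quaternary.

**Step 3**
Reactants: 3 prop-2-en-1-yl 2,2-dimethyl-3-oxopropanoate; 4 2-(triphenylphosphoranylidene)propanal
Product: 5 prop-2-en-1-yl (3E)-2,2,4-trimethyl-5-oxopent-3-enoate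
Conditions: toluene, 110 °C
Reagents that add atoms: none
Why: Wittig olefination with the formyl-stabilised ylide should give the (E)-enal, the reversible addition placing the quaternary carbon trans to the formyl group, and the hindered conjugated product should not react a second time.

**Step 4**
Reactants: 5 prop-2-en-1-yl (3E)-2,2,4-trimethyl-5-oxopent-3-enoate
Product: 6 (2E)-2,4,4-trimethyl-5-oxo-5-(prop-2-en-1-yloxy)pent-2-enoic acid
Conditions: NaClO2, NaH2PO4, 2-methylbut-2-ene, t-BuOH/H2O, 20 °C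
Reagents that add atoms: sodium chlorite, [Na+].[O-]Cl=O
Why: Pinnick oxidation converts the enal into the acid without touching the alkene geometry; 2-methylbut-2-ene traps the hypochlorous acid before it can add to the allyl group.

**Step 5**
Reactants: 7 [(4R)-2,2-dimethyl-1,3-dioxolan-4-yl]methanol ((R)-solketal); 4 2-(triphenylphosphoranylidene)propanal
Product: 9 (2E)-3-[(4R)-2,2-dimethyl-1,3-dioxolan-4-yl]-2-methylprop-2-enal, via glyceraldehyde acetonide 8 (not isolated)
Conditions: TEMPO (10 mol %), PhI(OAc)2, CH2Cl2, 20 °C; then 4, 40 °C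
Reagents that add atoms: none
Why: One-pot alcohol oxidation and Wittig olefination avoids isolating the configurationally labile α-alkoxy aldehyde; the stereocentre (future C11) is not involved and the stabilised ylide should give the (E)-enal.

**Step 6**
Reactants: 9 (2E)-3-[(4R)-2,2-dimethyl-1,3-dioxolan-4-yl]-2-methylprop-2-enal
Product: 10 (4R)-2,2-dimethyl-4-[(1E)-2-methylbuta-1,3-dien-1-yl]-1,3-dioxolane
Conditions: Ph3PCH3Br, KN(SiMe3)2, THF, −78 → 0 °C
Reagents that add atoms: methyltriphenylphosphonium bromide, C[P+](c1ccccc1)(c1ccccc1)c1ccccc1.[Br-]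
Why: Wittig methylenation of the enal (1,2-addition at low temperature, faster than γ-deprotonation) should give the (E)-diene without change at the dioxolane stereocentre.

**Step 7**
Reactants: 10 (4R)-2,2-dimethyl-4-[(1E)-2-methylbuta-1,3-dien-1-yl]-1,3-dioxolane
Product: 11 (2R,3E)-4-methylhexa-3,5-diene-1,2-diol
Conditions: pyridinium p-toluenesulfonate (0.2 equiv), MeOH, 20 °C
Reagents that add atoms: none
Why: Acid-catalysed transacetalisation to methanol frees the diol; the weak acid and the β-oxygen should keep the dienylic C–O bond from ionising.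

**Step 8**
Reactants: 11 (2R,3E)-4-methylhexa-3,5-diene-1,2-diol
Product: 12 (2R,3E)-1-{[tert-butyl(dimethyl)silyl]oxy}-4-methylhexa-3,5-dien-2-ol
Conditions: TBSCl (1.05 equiv), imidazole, CH2Cl2, −20 → 0 °C
Reagents that add atoms: tert-butyldimethylsilyl chloride, CC(C)(C)[Si](C)(C)Cl
Why: Silylation should take the less hindered primary hydroxyl (steric differentiation), leaving the secondary dienylic alcohol for the tether.

**Step 9**
Reactants: 6 (2E)-2,4,4-trimethyl-5-oxo-5-(prop-2-en-1-yloxy)pent-2-enoic acid; 12 (2R,3E)-1-{[tert-butyl(dimethyl)silyl]oxy}-4-methylhexa-3,5-dien-2-ol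
Product: 13 1-[(2R,3E)-1-{[tert-butyl(dimethyl)silyl]oxy}-4-methylhexa-3,5-dien-2-yl] 5-(prop-2-en-1-yl) (2E)-2,4,4-trimethylpent-2-enedioate
Conditions: DCC, DMAP, CH2Cl2, 0 → 20 °C
Reagents that add atoms: none
Why: Steglich esterification acylates the alcohol oxygen, so the carbinol configuration is retained, and acid 6 has no γ-hydrogen that could allow deconjugation under DMAP.

**Step 10**
Reactants: 13 triene ester (dienyl ester of the (E)-2-methylalkenoic acid)
Product: 14 prop-2-en-1-yl 2-[(3R,3aR,7R,7aR)-3-({[tert-butyl(dimethyl)silyl]oxy}methyl)-4,7a-dimethyl-1-oxo-1,3,3a,6,7,7a-hexahydro-2-benzofuran-7-yl]-2-methylpropanoate (ring B with C7=C8 alkene and trans-fused γ-lactone)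
Conditions: 1,2-dichlorobenzene (0.01 M), BHT (cat.), 180 °C, sealed tube
Reagents that add atoms: none
Why: Heating should bring the s-cis diene (C6–C9) and the tethered (E)-trisubstituted alkene (C5=C10) together in a concerted, asynchronous, suprafacial [4+2] cycloaddition; the closest known reaction type is the thermal type 1 intramolecular Diels–Alder reaction of ester-tethered 1,3,8-nonatrienes (pentadienyl acrylates). Ring B is closed as the six-membered carbocycle by the new C5–C6 and C9–C10 bonds, and the γ-lactone is closed in the fused mode by the same C9–C10 bond through the three-atom C11–O–C(=O) tether. C5 and C10 are fixed relative to each other by suprafacial addition to the (E)-alkene (C4 cis to the C10 methyl), and C9 relative to C10 by the exo orientation of the tether carbonyl, which gives the trans ring fusion. The absolute sense comes from the C11 stereocentre: allylic 1,3-strain with the cis C8 methyl should hold the C11–H bond in the diene plane, so the ester oxygen, and with it the dienophile, reaches one diene face while the silyloxymethyl group points to the other. The step needs trans over cis fusion and one diene face; both rest on the C8 methyl acting on the C11 stereocentre, the same conformational lock that places the tether oxygen where the exo carbonyl bridges best, and any minor isomers would be diastereomers removable by chromatography.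

**Step 11**
Reactants: 14 trans-fused γ-lactone
Product: 17 2-[(1R)-1,2-bis{[tert-butyl(dimethyl)silyl]oxy}ethyl]-1,3-dimethyl-6-[2-methyl-1-oxo-1-(prop-2-en-1-yloxy)propan-2-yl]cyclohex-3-ene-1-carboxylic acid (C5/C9/C10 as in 14), via lithium hydroxy carboxylate 15 (not isolated), via silyl ester 16 (not isolated)
Conditions: LiOH, THF/H2O, 40 °C; evaporate; TBSOTf, 2,6-lutidine, CH2Cl2, 0 °C; K2CO3, THF/H2O, 20 °C; pH 4 work-up
Reagents that add atoms: lithium hydroxide, [Li+].[OH-]; tert-butyldimethylsilyl trifluoromethanesulfonate, CC(C)(C)[Si](C)(C)OS(=O)(=O)C(F)(F)F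
Why: Saponification should open the strained trans-fused lactone faster than the hindered allyl ester; silylation of alkoxide and carboxylate followed by selective hydrolysis of the labile silyl ester blocks relactonisation (a silyl shift between the vicinal oxygens is harmless because both end up silylated).

**Step 12**
Reactants: 17 bis-silyl ether acid
Product: 19 diazoketone (carboxyl of 17 replaced by C(=O)CHN2), via acid chloride 18 (not isolated)
Conditions: 1-chloro-N,N,2-trimethylprop-1-en-1-amine, CH2Cl2, 0 → 20 °C; then CH2N2 (excess), Et2O, 0 °C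
Reagents that add atoms: diazomethane, C=[N+]=[N-]
Why: The neutral α-chloroenamine converts the hindered acid into its chloride without acid that could cleave the silyl ethers, and diazomethane then acylates to the diazoketone (first half of the Arndt–Eistert homologation).

**Step 13**
Reactants: 19 diazoketone
Product: 21 2-(trimethylsilyl)ethyl {2-[(1R)-1,2-bis{[tert-butyl(dimethyl)silyl]oxy}ethyl]-1,3-dimethyl-6-[2-methyl-1-oxo-1-(prop-2-en-1-yloxy)propan-2-yl]cyclohex-3-en-1-yl}acetate, via ketene 20 (not isolated)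
Conditions: hν (365 nm), Me3SiCH2CH2OH (10 equiv), THF, 20 °C
Reagents that add atoms: 2-(trimethylsilyl)ethanol, C[Si](C)(C)CCO
Why: Photochemical Wolff rearrangement moves C10 with retention to the carbene carbon and the ketene is trapped by the alcohol, which inserts C1 between C10 and the carboxyl; the excess alcohol should outrun any intramolecular ketene–alkene addition.

**Step 14**
Reactants: 21 homologated bis-silyl ether diester
Product: 22 2-(trimethylsilyl)ethyl {2-[(1R)-1,2-dihydroxyethyl]-1,3-dimethyl-6-[2-methyl-1-oxo-1-(prop-2-en-1-yloxy)propan-2-yl]cyclohex-3-en-1-yl}acetate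
Conditions: HF·pyridine, pyridine, THF, 0 → 20 °C
Reagents that add atoms: none
Why: Buffered HF desilylation frees the vicinal diol while the 2-(trimethylsilyl)ethyl ester, which needs naked fluoride, should survive; the diol is used at once so that it cannot lactonise onto the C2 ester.

**Step 15**
Reactants: 22 diol
Product: 23 2-(trimethylsilyl)ethyl {2-formyl-1,3-dimethyl-6-[2-methyl-1-oxo-1-(prop-2-en-1-yloxy)propan-2-yl]cyclohex-3-en-1-yl}acetate (C11 aldehyde)
Conditions: NaIO4, THF/pH 7 phosphate buffer, 0 °C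
Reagents that add atoms: none
Why: Periodate glycol cleavage excises the auxiliary carbon and leaves C11 as the aldehyde under neutral conditions, so that C9 of this α-cyclocitral-type β,γ-unsaturated aldehyde should be neither epimerised nor brought into conjugation.

**Step 16**
Reactants: 23 C11 aldehyde; 24 1-(triphenylphosphoranylidene)propan-2-one
Product: 25 2-(trimethylsilyl)ethyl {1,3-dimethyl-6-[2-methyl-1-oxo-1-(prop-2-en-1-yloxy)propan-2-yl]-2-[(1E)-3-oxobut-1-en-1-yl]cyclohex-3-en-1-yl}acetate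
Conditions: toluene, 80 °C
Reagents that add atoms: none
Why: Wittig olefination with the acetyl-stabilised ylide is base-free, so the sensitive aldehyde should be converted into the (E)-enone (an α-ionone-type system) with C9 intact.

**Step 17**
Reactants: 25 enone
Product: 26 2-(trimethylsilyl)ethyl {1,3-dimethyl-6-[2-methyl-1-oxo-1-(prop-2-en-1-yloxy)propan-2-yl]-2-(3-oxobutyl)cyclohex-3-en-1-yl}acetate (C13 methyl ketone)
Conditions: [(Ph3P)CuH]6, H2O (5 equiv), toluene, 20 °C
Reagents that add atoms: none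
Why: Copper hydride conjugate reduction is chemoselective for the enone and should leave the ring alkene, the allyl group and both esters untouched.

**Step 18**
Reactants: 26 C13 methyl ketone
Product: 28 prop-2-en-1-yl 2-[8-iodo-1,5-dimethyl-3-oxo-9-(3-oxobutyl)-2-oxabicyclo[3.3.1]nonan-6-yl]-2-methylpropanoate (iodine anti to the lactone oxygen; other centres as in 29), via ammonium carboxylate 27 (not isolated)
Conditions: Bu4NF, THF, 0 → 20 °C; then NaHCO3, I2, MeCN/H2O, 0 → 20 °C, dark
Reagents that add atoms: iodine, II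
Why: Fluoride fragments the 2-(trimethylsilyl)ethyl ester and the carboxylate then closes the bridged δ-lactone by 6-exo attack on the tertiary C8 of the iodonium ion (iodolactonisation); only the ring face that carries the C10 acetate arm can be reached, so the C8 oxygen is set cis to that arm with iodine anti on C7.

**Step 19**
Reactants: 28 iodolactone
Product: 29 prop-2-en-1-yl 2-[(1S,5R,6S,9S)-1,5-dimethyl-3-oxo-9-(3-oxobutyl)-2-oxabicyclo[3.3.1]nonan-6-yl]-2-methylpropanoate
Conditions: Bu3SnH, AIBN, toluene, 80 °C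
Reagents that add atoms: none
Why: Radical chain reduction replaces iodine by hydrogen; a high stannane concentration suppresses acyloxy shift of the β-acyloxy radical, and ketone, lactone and allyl ester are inert.

**Step 20**
Reactants: 29 keto lactone
Product: 30 prop-2-en-1-yl 2-[(1S,5R,6S,9S)-1,5-dimethyl-9-{2-[(2R)-2-methyloxiran-2-yl]ethyl}-3-oxo-2-oxabicyclo[3.3.1]nonan-6-yl]-2-methylpropanoate
Conditions: Me3S(O)I, NaH, THF; then LaLi3[(R)-binaphthoxide]3 (5 mol %), (2,4,6-(MeO)3C6H2)3P=O (5 mol %), 5 Å molecular sieves, THF, 20 °C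
Reagents that add atoms: trimethylsulfoxonium iodide, C[S+](C)(C)=O.[I-]
Why: The catalytic asymmetric Corey–Chaykovsky epoxidation of methyl ketones with the lanthanum–lithium binaphthoxide complex is reagent-controlled, so C13 is set by the catalyst antipode independently of the remote ring stereocentres; the sulfoxonium ylide should prefer the ketone over the hindered lactone and ester.

**Step 21**
Reactants: 30 epoxide
Product: 31 prop-2-en-1-yl 2-[(1S,5R,6S,9S)-9-[(3R)-3-hydroxy-3-methylpent-4-en-1-yl]-1,5-dimethyl-3-oxo-2-oxabicyclo[3.3.1]nonan-6-yl]-2-methylpropanoate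
Conditions: Me3SI, n-BuLi, THF, −10 → 20 °C
Reagents that add atoms: trimethylsulfonium iodide, C[S+](C)C.[I-]
Why: Dimethylsulfonium methylide opens the epoxide at its CH2 (SN2) and the resulting sulfonium salt eliminates dimethyl sulfide to give the one-carbon-homologated allylic alcohol; the C13–O bond is never broken, so its configuration is retained.

**Step 22**
Reactants: 31 allyl ester of the target
Product: 32 2-[(1S,5R,6S,9S)-9-[(3R)-3-hydroxy-3-methylpent-4-en-1-yl]-1,5-dimethyl-3-oxo-2-oxabicyclo[3.3.1]nonan-6-yl]-2-methylpropanoic acid (CNP0198729.3)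
Conditions: Pd(PPh3)4 (5 mol %), morpholine, THF, 20 °C; pH 4 buffer work-up
Reagents that add atoms: none
Why: Tsuji–Trost deallylation: zerovalent palladium ionises only the allyl carboxylate and morpholine captures the allyl group, while the tertiary allylic alcohol (hydroxide is no leaving group) and the acid-sensitive tertiary lactone should stay intact.

**Compound list**

1 | 3-hydroxy-2,2-dimethylpropanoic acid | CC(C)(CO)C(=O)O | starting material
2 | prop-2-en-1-yl 3-hydroxy-2,2-dimethylpropanoate | CC(C)(CO)C(=O)OCC=C | intermediate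
3 | prop-2-en-1-yl 2,2-dimethyl-3-oxopropanoate | CC(C)(C=O)C(=O)OCC=C | intermediate
4 | 2-(triphenylphosphoranylidene)propanal | CC(C=O)=P(c1ccccc1)(c1ccccc1)c1ccccc1 | starting material
5 | prop-2-en-1-yl (3E)-2,2,4-trimethyl-5-oxopent-3-enoate | C=CCOC(=O)C(C)(C)/C=C(\C)C=O | intermediate
6 | (2E)-2,4,4-trimethyl-5-oxo-5-(prop-2-en-1-yloxy)pent-2-enoic acid | C=CCOC(=O)C(C)(C)/C=C(\C)C(=O)O | intermediate
7 | [(4R)-2,2-dimethyl-1,3-dioxolan-4-yl]methanol | OC[C@@H]1COC(C)(C)O1 | starting material
8 | (4S)-2,2-dimethyl-1,3-dioxolane-4-carbaldehyde | O=C[C@@H]1COC(C)(C)O1 | intermediate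
9 | (2E)-3-[(4R)-2,2-dimethyl-1,3-dioxolan-4-yl]-2-methylprop-2-enal | O=C/C(C)=C/[C@@H]1COC(C)(C)O1 | intermediate
10 | (4R)-2,2-dimethyl-4-[(1E)-2-methylbuta-1,3-dien-1-yl]-1,3-dioxolane | C=C/C(C)=C/[C@@H]1COC(C)(C)O1 | intermediate
11 | (2R,3E)-4-methylhexa-3,5-diene-1,2-diol | C=C/C(C)=C/[C@@H](O)CO | intermediate
12 | (2R,3E)-1-{[tert-butyl(dimethyl)silyl]oxy}-4-methylhexa-3,5-dien-2-ol | C=C/C(C)=C/[C@@H](O)CO[Si](C)(C)C(C)(C)C | intermediate
13 | 1-[(2R,3E)-1-{[tert-butyl(dimethyl)silyl]oxy}-4-methylhexa-3,5-dien-2-yl] 5-(prop-2-en-1-yl) (2E)-2,4,4-trimethylpent-2-enedioate | C=CCOC(=O)C(C)(C)/C=C(\C)C(=O)O[C@@H](CO[Si](C)(C)C(C)(C)C)/C=C(\C)C=C | intermediate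
14 | prop-2-en-1-yl 2-[(3R,3aR,7R,7aR)-3-({[tert-butyl(dimethyl)silyl]oxy}methyl)-4,7a-dimethyl-1-oxo-1,3,3a,6,7,7a-hexahydro-2-benzofuran-7-yl]-2-methylpropanoate | CC1=CC[C@H](C(C)(C)C(=O)OCC=C)[C@@]2(C)C(=O)O[C@@H](CO[Si](C)(C)C(C)(C)C)[C@H]12 | intermediate
15 | lithium 2-[(1R)-2-{[tert-butyl(dimethyl)silyl]oxy}-1-hydroxyethyl]-1,3-dimethyl-6-[2-methyl-1-oxo-1-(prop-2-en-1-yloxy)propan-2-yl]cyclohex-3-ene-1-carboxylate (ring centres as in 14) | CC1=CC[C@H](C(C)(C)C(=O)OCC=C)[C@@](C)(C(=O)[O-])[C@@H]1[C@@H](O)CO[Si](C)(C)C(C)(C)C.[Li+] | intermediate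
16 | tert-butyl(dimethyl)silyl ester of acid 17 | CC1=CC[C@H](C(C)(C)C(=O)OCC=C)[C@@](C)(C(=O)O[Si](C)(C)C(C)(C)C)[C@@H]1[C@@H](O[Si](C)(C)C(C)(C)C)CO[Si](C)(C)C(C)(C)C | intermediate
17 | 2-[(1R)-1,2-bis{[tert-butyl(dimethyl)silyl]oxy}ethyl]-1,3-dimethyl-6-[2-methyl-1-oxo-1-(prop-2-en-1-yloxy)propan-2-yl]cyclohex-3-ene-1-carboxylic acid (carboxyl trans to both neighbouring side chains, as in 14) | CC1=CC[C@H](C(C)(C)C(=O)OCC=C)[C@@](C)(C(=O)O)[C@@H]1[C@@H](O[Si](C)(C)C(C)(C)C)CO[Si](C)(C)C(C)(C)C | intermediate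
18 | acid chloride of 17 | CC1=CC[C@H](C(C)(C)C(=O)OCC=C)[C@@](C)(C(=O)Cl)[C@@H]1[C@@H](O[Si](C)(C)C(C)(C)C)CO[Si](C)(C)C(C)(C)C | intermediate
19 | diazoketone: carboxyl of 17 replaced by diazoacetyl, C(=O)CHN2 | CC1=CC[C@H](C(C)(C)C(=O)OCC=C)[C@@](C)(C(=O)C=[N+]=[N-])[C@@H]1[C@@H](O[Si](C)(C)C(C)(C)C)CO[Si](C)(C)C(C)(C)C | intermediate
20 | ketene: C10 carries CH=C=O in place of the diazoacetyl group of 19 | CC1=CC[C@H](C(C)(C)C(=O)OCC=C)[C@@](C)(C=C=O)[C@@H]1[C@@H](O[Si](C)(C)C(C)(C)C)CO[Si](C)(C)C(C)(C)C | intermediate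
21 | 2-(trimethylsilyl)ethyl {2-[(1R)-1,2-bis{[tert-butyl(dimethyl)silyl]oxy}ethyl]-1,3-dimethyl-6-[2-methyl-1-oxo-1-(prop-2-en-1-yloxy)propan-2-yl]cyclohex-3-en-1-yl}acetate (ring centres as in 17) | CC1=CC[C@H](C(C)(C)C(=O)OCC=C)[C@@](C)(CC(=O)OCC[Si](C)(C)C)[C@@H]1[C@@H](O[Si](C)(C)C(C)(C)C)CO[Si](C)(C)C(C)(C)C | intermediate
22 | 2-(trimethylsilyl)ethyl {2-[(1R)-1,2-dihydroxyethyl]-1,3-dimethyl-6-[2-methyl-1-oxo-1-(prop-2-en-1-yloxy)propan-2-yl]cyclohex-3-en-1-yl}acetate (ring centres as in 17) | CC1=CC[C@H](C(C)(C)C(=O)OCC=C)[C@@](C)(CC(=O)OCC[Si](C)(C)C)[C@@H]1[C@@H](O)CO | intermediate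
23 | 2-(trimethylsilyl)ethyl {2-formyl-1,3-dimethyl-6-[2-methyl-1-oxo-1-(prop-2-en-1-yloxy)propan-2-yl]cyclohex-3-en-1-yl}acetate (formyl trans to the acetate arm) | CC1=CC[C@H](C(C)(C)C(=O)OCC=C)[C@@](C)(CC(=O)OCC[Si](C)(C)C)[C@@H]1C=O | intermediate
24 | 1-(triphenylphosphoranylidene)propan-2-one | CC(=O)C=P(c1ccccc1)(c1ccccc1)c1ccccc1 | starting material
25 | 2-(trimethylsilyl)ethyl {1,3-dimethyl-6-[2-methyl-1-oxo-1-(prop-2-en-1-yloxy)propan-2-yl]-2-[(1E)-3-oxobut-1-en-1-yl]cyclohex-3-en-1-yl}acetate (ring centres as in 23) | CC1=CC[C@H](C(C)(C)C(=O)OCC=C)[C@@](C)(CC(=O)OCC[Si](C)(C)C)[C@@H]1/C=C/C(C)=O | intermediate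
26 | 2-(trimethylsilyl)ethyl {1,3-dimethyl-6-[2-methyl-1-oxo-1-(prop-2-en-1-yloxy)propan-2-yl]-2-(3-oxobutyl)cyclohex-3-en-1-yl}acetate (ring centres as in 23) | CC1=CC[C@H](C(C)(C)C(=O)OCC=C)[C@@](C)(CC(=O)OCC[Si](C)(C)C)[C@@H]1CCC(C)=O | intermediate
27 | tetrabutylammonium {1,3-dimethyl-6-[2-methyl-1-oxo-1-(prop-2-en-1-yloxy)propan-2-yl]-2-(3-oxobutyl)cyclohex-3-en-1-yl}acetate | CC1=CC[C@H](C(C)(C)C(=O)OCC=C)[C@@](C)(CC(=O)[O-])[C@@H]1CCC(C)=O.CCCC[N+](CCCC)(CCCC)CCCC | intermediate
28 | prop-2-en-1-yl 2-[8-iodo-1,5-dimethyl-3-oxo-9-(3-oxobutyl)-2-oxabicyclo[3.3.1]nonan-6-yl]-2-methylpropanoate (iodine anti to the lactone oxygen; other centres as in 29) | CC(=O)CC[C@H]1[C@]2(C)CC(=O)O[C@@]1(C)[C@H](I)C[C@@H]2C(C)(C)C(=O)OCC=C | intermediate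
29 | prop-2-en-1-yl 2-[(1S,5R,6S,9S)-1,5-dimethyl-3-oxo-9-(3-oxobutyl)-2-oxabicyclo[3.3.1]nonan-6-yl]-2-methylpropanoate | CC(=O)CC[C@H]1[C@]2(C)CC(=O)O[C@@]1(C)CC[C@@H]2C(C)(C)C(=O)OCC=C | intermediate
30 | prop-2-en-1-yl 2-[(1S,5R,6S,9S)-1,5-dimethyl-9-{2-[(2R)-2-methyloxiran-2-yl]ethyl}-3-oxo-2-oxabicyclo[3.3.1]nonan-6-yl]-2-methylpropanoate | C[C@]3(CO3)CC[C@H]1[C@]2(C)CC(=O)O[C@@]1(C)CC[C@@H]2C(C)(C)C(=O)OCC=C | intermediate
31 | prop-2-en-1-yl 2-[(1S,5R,6S,9S)-9-[(3R)-3-hydroxy-3-methylpent-4-en-1-yl]-1,5-dimethyl-3-oxo-2-oxabicyclo[3.3.1]nonan-6-yl]-2-methylpropanoate | C=C[C@](C)(O)CC[C@H]1[C@]2(C)CC(=O)O[C@@]1(C)CC[C@@H]2C(C)(C)C(=O)OCC=C | intermediate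
32 | 2-[(1S,5R,6S,9S)-9-[(3R)-3-hydroxy-3-methylpent-4-en-1-yl]-1,5-dimethyl-3-oxo-2-oxabicyclo[3.3.1]nonan-6-yl]-2-methylpropanoic acid | C=C[C@](C)(O)CC[C@H]1[C@]2(C)CC(=O)O[C@@]1(C)CC[C@@H]2C(C)(C)C(=O)O | target

**Count**

Total steps: 22. Longest linear sequence: 18 steps (steps 1–4 or 5–8, then 9–22).

**Steps most likely to fail**

Step 10. The hindered trisubstituted dienophile may add so slowly that ionisation or elimination of the secondary dienylic ester competes, or cycloaddition may leak through the endo tether or the other diene face. The fallback sets out from 6 and returns at 23; absolute control then comes from resolution instead of the tether stereocentre. (E)-3-Methylpent-2-en-4-yn-1-ol is semihydrogenated (H2, Pd/CaCO3 poisoned with Pb(OAc)2, quinoline) to (2E)-3-methylpenta-2,4-dien-1-ol F1, which is esterified with 6 (DCC, DMAP) to the primary dienyl ester F2. The thermally more robust F2 is cyclised under the conditions of step 10 to the racemic trans-fused lactone F3, which is resolved by preparative chromatography on a chiral stationary phase to the (3aR,7R,7aR)-lactone F4. Saponification and silylation as in step 11 give the silyl ether acid F5; homologation as in steps 12 and 13 gives the diazoketone F6 and then the 2-(trimethylsilyl)ethyl ester F7; HF·pyridine frees the primary alcohol F8, and Dess–Martin oxidation gives 23.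

Step 18. Ring closure demands the ring B conformer in which the C10 acetate arm, the C4 group and the C9 chain are all axial, and it also places iodine axial on C7; the iodonium ion may therefore revert without cyclising, or iodine may be consumed at the allyl group. The fallback sets out from 26 and returns at 29, and needs no substituent on C7 during ring closure. Mukaiyama hydration of the ring alkene (Mn(dpm)3, dpm = 2,2,6,6-tetramethylheptane-3,5-dionate, PhSiH3, O2, i-PrOH) should give the tertiary alcohol F9; the trisubstituted alkene is the better hydrogen-atom acceptor than the allyl group, and oxygen should enter anti to the axial C10 methyl, on the face of the acetate arm. Bu4NF then releases the hydroxy acid F10, and the lactone is closed by carboxyl activation (2-methyl-6-nitrobenzoic anhydride, DMAP, Et3N, high dilution) to 29.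

Step 21. The strongly nucleophilic sulfonium ylide may attack or enolise the strained lactone before it opens the epoxide. The fallback sets out from 29 and returns at 31. Catalytic asymmetric alkynylation of the ketone (Me3SiC≡CH, Me2Zn, chiral salen ligand; organozinc reagents do not touch lactones or esters) should give the silylated propargylic alcohol F11, the minor C13 epimer being removed by chromatography. Bu4NF/AcOH gives the ethynyl carbinol F12, and semihydrogenation (H2, Pd/CaCO3 poisoned with Pb(OAc)2, quinoline) gives 31.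

**Further compounds**

F1 | step 10 | (2E)-3-methylpenta-2,4-dien-1-ol | C=C/C(C)=C/CO
F2 | step 10 | 1-[(2E)-3-methylpenta-2,4-dien-1-yl] 5-(prop-2-en-1-yl) (2E)-2,4,4-trimethylpent-2-enedioate | C=CCOC(=O)C(C)(C)/C=C(\C)C(=O)OC/C=C(\C)C=C
F3 | step 10 | racemic prop-2-en-1-yl 2-[(3aR*,7R*,7aR*)-4,7a-dimethyl-1-oxo-1,3,3a,6,7,7a-hexahydro-2-benzofuran-7-yl]-2-methylpropanoate | CC1=CC[C@H](C(C)(C)C(=O)OCC=C)[C@@]2(C)C(=O)OC[C@H]12
F4 | step 10 | prop-2-en-1-yl 2-[(3aR,7R,7aR)-4,7a-dimethyl-1-oxo-1,3,3a,6,7,7a-hexahydro-2-benzofuran-7-yl]-2-methylpropanoate, single enantiomer | CC1=CC[C@H](C(C)(C)C(=O)OCC=C)[C@@]2(C)C(=O)OC[C@H]12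
F5 | step 10 | 2-({[tert-butyl(dimethyl)silyl]oxy}methyl)-1,3-dimethyl-6-[2-methyl-1-oxo-1-(prop-2-en-1-yloxy)propan-2-yl]cyclohex-3-ene-1-carboxylic acid (ring centres as in 17) | CC1=CC[C@H](C(C)(C)C(=O)OCC=C)[C@@](C)(C(=O)O)[C@@H]1CO[Si](C)(C)C(C)(C)C
F6 | step 10 | diazoketone: carboxyl of F5 replaced by diazoacetyl | CC1=CC[C@H](C(C)(C)C(=O)OCC=C)[C@@](C)(C(=O)C=[N+]=[N-])[C@@H]1CO[Si](C)(C)C(C)(C)C
F7 | step 10 | 2-(trimethylsilyl)ethyl {2-({[tert-butyl(dimethyl)silyl]oxy}methyl)-1,3-dimethyl-6-[2-methyl-1-oxo-1-(prop-2-en-1-yloxy)propan-2-yl]cyclohex-3-en-1-yl}acetate | CC1=CC[C@H](C(C)(C)C(=O)OCC=C)[C@@](C)(CC(=O)OCC[Si](C)(C)C)[C@@H]1CO[Si](C)(C)C(C)(C)C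
F8 | step 10 | 2-(trimethylsilyl)ethyl {2-(hydroxymethyl)-1,3-dimethyl-6-[2-methyl-1-oxo-1-(prop-2-en-1-yloxy)propan-2-yl]cyclohex-3-en-1-yl}acetate | CC1=CC[C@H](C(C)(C)C(=O)OCC=C)[C@@](C)(CC(=O)OCC[Si](C)(C)C)[C@@H]1CO
F9 | step 18 | tertiary alcohol: 26 with water added across C7=C8, hydroxyl on C8 cis to the acetate arm | CC(=O)CC[C@H]1[C@](C)(CC(=O)OCC[Si](C)(C)C)[C@@H](C(C)(C)C(=O)OCC=C)CC[C@]1(C)O
F10 | step 18 | hydroxy acid: free acetic acid corresponding to F9 | CC(=O)CC[C@H]1[C@](C)(CC(=O)O)[C@@H](C(C)(C)C(=O)OCC=C)CC[C@]1(C)O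
F11 | step 21 | prop-2-en-1-yl 2-[(1S,5R,6S,9S)-9-[(3R)-3-hydroxy-3-methyl-5-(trimethylsilyl)pent-4-yn-1-yl]-1,5-dimethyl-3-oxo-2-oxabicyclo[3.3.1]nonan-6-yl]-2-methylpropanoate | C[Si](C)(C)C#C[C@](C)(O)CC[C@H]1[C@]2(C)CC(=O)O[C@@]1(C)CC[C@@H]2C(C)(C)C(=O)OCC=C
F12 | step 21 | prop-2-en-1-yl 2-[(1S,5R,6S,9S)-9-[(3R)-3-hydroxy-3-methylpent-4-yn-1-yl]-1,5-dimethyl-3-oxo-2-oxabicyclo[3.3.1]nonan-6-yl]-2-methylpropanoate | C#C[C@](C)(O)CC[C@H]1[C@]2(C)CC(=O)O[C@@]1(C)CC[C@@H]2C(C)(C)C(=O)OCC=C
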